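**Retrosynthetic overview**

- Ring numbering: C1 (side-chain carbon), C2, C3 (free carbinol), C4, C5 (methoxy carbon), C6 (acetoxy carbinol); chain C1', C2' (acetoxy carbinol). The only ring is a cyclohexa-1,4-diene (C1=C2, C4=C5) whose two sp3 carbons C3 and C6 carry cis oxygens. This is the adduct pattern of an alkyne (C1, C2) with a 1,4-dioxygenated buta-1,3-diene (C3–C6), and the strategy rests on it.
- Last disconnection: the O3–Si bond of the O3-silyl ether of the target.
- Key disconnection: C1–C6 and C2–C3, a cobalt-catalysed [4+2] of a (1Z,3E)-1-acetoxy-2-methoxy-4-silyloxybutadiene with (R)-heptadec-1-yn-4-yl acetate. The single ring and both ring stereocentres are formed here.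
- Diene: from methyl (E)-4-chloro-3-methoxybut-2-enoate by reduction, oxidation, acetate displacement and vinylogous O-silylation.
- Alkyne: C2' from (R)-epichlorohydrin, through dodecyl Grignard opening, epoxide closure, acetylide opening and acetylation.

Key step: step 9

Assumption: which antipode of the bisphosphine binds the diene face that leads to the (3R,6S) ring cannot be foretold; the route is written with the one that delivers this ring, to be identified from the sense that the first run shows.

**Route**

Step 1
Reactants: 1 methyl (E)-4-chloro-3-methoxybut-2-enoate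
Product: 2 (E)-4-chloro-3-methoxybut-2-en-1-ol
Conditions: iBu2AlH (2.2 equiv), CH2Cl2, −78 °C; aq. potassium sodium tartrate work-up
Reagents that add atoms: none
Why: 1,2-reduction of the vinylogous carbonate ester by the aluminium hydride at low temperature (ester to allylic alcohol) should leave the enol ether, the alkene geometry and the primary chloride untouched, provided the work-up stays neutral.

Step 2
Reactants: 2 (E)-4-chloro-3-methoxybut-2-en-1-ol
Product: 3 (E)-4-chloro-3-methoxybut-2-enal
Conditions: MnO2 (activated, excess), CH2Cl2, 25 °C
Reagents that add atoms: none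
Why: allylic alcohol oxidation with MnO2 is neutral and heterogeneous, so the acid-labile methoxy enol ether should survive and the β-methoxy enal is obtained without over-oxidation.

Step 3
Reactants: 3 (E)-4-chloro-3-methoxybut-2-enal
Product: 4 (E)-2-methoxy-4-oxobut-2-en-1-yl acetate
Conditions: KOAc (1.5 equiv), NaI (cat.), DMF, 25 °C
Reagents that add atoms: potassium acetate, CC(=O)[O-].[K+]
Why: SN2 displacement of a chloride that is activated like an α-halo carbonyl by the adjacent vinylogous formyl group, with the weakly basic acetate as nucleophile and iodide as Finkelstein catalyst.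

Step 4
Reactants: 4 (E)-2-methoxy-4-oxobut-2-en-1-yl acetate
Product: 5 (1Z,3E)-4-[(tert-butyldimethylsilyl)oxy]-2-methoxybuta-1,3-dien-1-yl acetate
Conditions: TBSOTf (1.1 equiv), Et3N (1.5 equiv), Et2O, −78 → 0 °C; cold aq. NaHCO3/pentane work-up, bulb-to-bulb distillation
Reagents that add atoms: tert-butyldimethylsilyl trifluoromethanesulfonate, CC(C)(C)[Si](C)(C)OS(=O)(=O)C(F)(F)F
Why: soft vinylogous enolisation (silyl dienol ether formation from an enal), in which O-silylation gives a methoxy-stabilised silyloxyallyl cation and the amine removes a γ-proton from CH2OAc; the s-trans enal should give the 3E silyloxyalkene and the acetoxy group should settle trans to the vinyl residue (1Z).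

Step 5
Reactants: 6 1-bromododecane; 7 (R)-epichlorohydrin
Product: 9 (R)-1-chloropentadecan-2-ol, via dodecylmagnesium bromide 8 (not isolated)
Conditions: Mg, THF, 40 °C; then 7, CuI (10 mol%), THF, −40 → 0 °C; aq. NH4Cl
Reagents that add atoms: none
Why: copper-catalysed Grignard opening of the epoxide at its unsubstituted carbon is faster than attack at CH2Cl and does not touch the C–O bond of the stereocentre, so the R configuration of 7 is carried into the chlorohydrin.

Step 6
Reactants: 9 (R)-1-chloropentadecan-2-ol
Product: 10 (R)-2-tridecyloxirane
Conditions: NaOH (powdered), Et2O, 25 °C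
Reagents that add atoms: none
Why: intramolecular Williamson etherification, in which the alkoxide displaces chloride at the primary carbon, so the stereocentre is not involved and stays R.

Step 7
Reactants: 10 (R)-2-tridecyloxirane
Product: 11 (R)-heptadec-1-yn-4-ol
Conditions: LiC≡CH·H2NCH2CH2NH2 (1.5 equiv), DMSO, 25 °C; aq. NH4Cl
Reagents that add atoms: lithium acetylide–ethylenediamine complex, [Li+].[C-]#C.NCCN
Why: SN2 opening of a terminal epoxide by acetylide at the unsubstituted carbon gives the homopropargylic alcohol with the carbinol configuration unchanged.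

Step 8
Reactants: 11 (R)-heptadec-1-yn-4-ol
Product: 12 (R)-heptadec-1-yn-4-yl acetate
Conditions: Ac2O, pyridine, DMAP (cat.), CH2Cl2, 25 °C
Reagents that add atoms: acetic anhydride, CC(=O)OC(C)=O
Why: DMAP-catalysed O-acylation of a secondary alcohol proceeds with retention and installs the C2' acetate of the target before the ring is built.

Step 9
Reactants: 5 (1Z,3E)-4-[(tert-butyldimethylsilyl)oxy]-2-methoxybuta-1,3-dien-1-yl acetate; 12 (R)-heptadec-1-yn-4-yl acetate
Product: 13 (1S,4R)-6-[(2R)-2-acetoxypentadecyl]-4-[(tert-butyldimethylsilyl)oxy]-2-methoxycyclohexa-2,5-dien-1-yl acetate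
Conditions: CoBr2 (10 mol%), C2-symmetric 2,4-bis(diphenylphosphino)pentane (10 mol%, enantiomer chosen for the ring configuration of 13), Zn (20 mol%), ZnI2 (20 mol%), 5 (1.5 equiv), CH2Cl2, 25 °C, slow addition of 12
Reagents that add atoms: none
Why: Proposed new method: Zn reduces the CoBr2–bisphosphine complex to monovalent cobalt and ZnI2 takes up bromide, so a cationic cobalt centre binds diene 5 in its s-cis form (η4) and alkyne 12 (η2); oxidative cyclisation joins the unsubstituted alkyne carbon C2 to the silyloxy terminus C3 to give a trivalent η3-allyl σ-vinyl cobalt species, and reductive elimination then joins C1 to the acetoxy terminus C6. The closest known reaction is the cobalt-catalysed neutral [4+2] cycloaddition of terminal alkynes with alkyl- and silyloxy-substituted buta-1,3-dienes to cyclohexa-1,4-dienes, which also runs enantioselectively with chiral bisphosphines but has not been applied to a 1,4-dioxygenated 2-alkoxydiene. The six-membered ring closes by C–C reductive elimination from the seven-membered metallacycle, that is as a metal-templated suprafacial [4+2], so the mismatch of two electron-rich partners that blocks the thermal reaction does not apply. C3 and C6 are created together: both oxygens point outward in the s-cis (1Z,3E) diene, so addition of the alkyne to one face makes them cis, and the face, hence the absolute configuration (3R,6S in ring numbering), is chosen by the C2-symmetric ligand because the C2' centre of 12 is too remote. The step needs the regiochemistry in which the alkyl-bearing alkyne carbon meets the acetoxy terminus; the steric difference between the bulky silyloxy terminus (which should pair with the alkyne CH in the first bond formation) and the small acetoxy terminus favours it, the bite angle of the ligand tunes it, and a (1E) diene isomer cannot reach the s-cis form and stays a spectator. The conditions are aprotic and nearly neutral, as the skipped diene with two allylic C–O bonds requires.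

Step 10
Reactants: 13 (1S,4R)-6-[(2R)-2-acetoxypentadecyl]-4-[(tert-butyldimethylsilyl)oxy]-2-methoxycyclohexa-2,5-dien-1-yl acetate
Product: 14 (1S,4R)-6-[(2R)-2-acetoxypentadecyl]-4-hydroxy-2-methoxycyclohexa-2,5-dien-1-yl acetate
Conditions: Bu4NF (3 equiv), AcOH (3 equiv), THF, 0 → 25 °C
Reagents that add atoms: none
Why: fluoride-driven cleavage of the Si–O bond (silyl ether deprotection) under acetic acid buffering is neither basic enough to cleave or shift the acetates nor acidic enough to hydrolyse the enol ether or trigger aromatisation, and no stereocentre is touched.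

**Compound list**

1 | methyl (E)-4-chloro-3-methoxybut-2-enoate | COC(=O)/C=C(/OC)CCl | starting material
2 | (E)-4-chloro-3-methoxybut-2-en-1-ol | OC/C=C(/OC)CCl | intermediate
3 | (E)-4-chloro-3-methoxybut-2-enal | O=C/C=C(/OC)CCl | intermediate
4 | (E)-2-methoxy-4-oxobut-2-en-1-yl acetate | O=C/C=C(/OC)COC(C)=O | intermediate
5 | (1Z,3E)-4-[(tert-butyldimethylsilyl)oxy]-2-methoxybuta-1,3-dien-1-yl acetate | CC(=O)O/C=C(OC)/C=C/O[Si](C)(C)C(C)(C)C | intermediate
6 | 1-bromododecane | CCCCCCCCCCCCBr | starting material
7 | (R)-epichlorohydrin | ClC[C@H]1CO1 | starting material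
8 | dodecylmagnesium bromide | CCCCCCCCCCCC[Mg]Br | intermediate
9 | (R)-1-chloropentadecan-2-ol | CCCCCCCCCCCCC[C@@H](O)CCl | intermediate
10 | (R)-2-tridecyloxirane | CCCCCCCCCCCCC[C@@H]1CO1 | intermediate
11 | (R)-heptadec-1-yn-4-ol | CCCCCCCCCCCCC[C@H](CC#C)O | intermediate
12 | (R)-heptadec-1-yn-4-yl acetate | CCCCCCCCCCCCC[C@H](CC#C)OC(C)=O | intermediate
13 | (1S,4R)-6-[(2R)-2-acetoxypentadecyl]-4-[(tert-butyldimethylsilyl)oxy]-2-methoxycyclohexa-2,5-dien-1-yl acetate | CCCCCCCCCCCCC[C@H](CC1=C[C@@H](O[Si](C)(C)C(C)(C)C)C=C(OC)[C@H]1OC(C)=O)OC(C)=O | intermediate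
14 | (1S,4R)-6-[(2R)-2-acetoxypentadecyl]-4-hydroxy-2-methoxycyclohexa-2,5-dien-1-yl acetate | CCCCCCCCCCCCC[C@H](CC1=C[C@@H](O)C=C(OC)[C@H]1OC(C)=O)OC(C)=O | target

**Step count and risks**

Total step count: 10. Longest linear sequence: 6 steps (steps 1–4, 9, 10; the alkyne branch, steps 5–8, 9, 10, is equally long).

Steps most likely to fail:

1. Step 9 (proposed new method).
   - What may go wrong: the termini may pair the wrong way in the oxidative cyclisation, since a 2-alkoxy group in the known bisphosphine systems steers the alkyne substituent to the para position, which here is the undesired isomer. The ligand may discriminate the diene faces too weakly, giving both ring configurations next to the fixed C2' centre. The zinc halides may ionise an allylic C–O bond, after which the ring aromatises, and the alkyne may cyclotrimerise.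
   - First adjustments: NaB[3,5-(CF3)2C6H3]4 in place of ZnI2, and ligands of other bite angle.
   - Fallback (known chemistry, sets out from 12 and comes back at 13): radical selenosulfonation of 12 with Se-phenyl 4-methylbenzenesulfonoselenoate (AIBN, benzene, 80 °C) should give (R,E)-2-(phenylselanyl)-1-[(4-methylphenyl)sulfonyl]heptadec-1-en-4-yl acetate F1. Oxidation with mCPBA and selenoxide syn-elimination, without base, should give (R)-1-[(4-methylphenyl)sulfonyl]heptadec-1-yn-4-yl acetate F2. A thermal normal-demand Diels–Alder reaction of F2 with diene 5 (toluene, 60–80 °C) should join the nucleophilic acetoxy terminus of the diene to the alkyl-bearing β-carbon of the alkynyl sulfone and give, with cis oxygens, the 5-[(4-methylphenyl)sulfonyl] derivative of 13 F3. No facial control is expected in this cycloaddition, so the two ring diastereomers would have to be separated by chromatography. Reductive desulfonylation of the vinyl sulfone (SmI2, DMPU, MeOH, THF, −78 °C) should then return 13.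

2. Step 4.
   - What may go wrong: the geometry of the enol acetate may be poorly controlled in the γ-deprotonation (acetoxy group turned inward), and the dienol ether may hydrolyse during isolation.
   - Fallback (sets out from 2 and comes back at 5): silylation of 2 (TBSCl, imidazole, DMF) should give tert-butyl{[(E)-4-chloro-3-methoxybut-2-en-1-yl]oxy}dimethylsilane F4. Oxidation of the allylic chloride with N-methylmorpholine N-oxide (NaI cat., MeCN, 25 °C) should give (E)-4-[(tert-butyldimethylsilyl)oxy]-2-methoxybut-2-enal F5. γ-Deprotonation with KN(SiMe3)2 (THF, −78 °C) and O-acetylation of the dienolate with Ac2O should give 5. The enol acetate geometry then follows from the s-trans enal, and the silyloxyalkene forms as a plain E-disubstituted alkene.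

3. Step 10.
   - What may go wrong: the secondary silyl ether may cleave slowly under buffered fluoride, so that on long exposure acetate is lost or AcOH is eliminated across the ring with aromatisation.
   - Fallback (sets out from 4 and comes back at 14): vinylogous silylation of 4 with Et3SiOTf/Et3N should give (1Z,3E)-2-methoxy-4-[(triethylsilyl)oxy]buta-1,3-dien-1-yl acetate F6. The cobalt cycloaddition of step 9 with 12 should give (1S,4R)-6-[(2R)-2-acetoxypentadecyl]-2-methoxy-4-[(triethylsilyl)oxy]cyclohexa-2,5-dien-1-yl acetate F7. The far more labile silyl group should then be removed with HF·pyridine buffered with pyridine (THF, 0 °C) to give 14.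

**Further compounds**

F1 | step 9 | (R,E)-2-(phenylselanyl)-1-[(4-methylphenyl)sulfonyl]heptadec-1-en-4-yl acetate | CCCCCCCCCCCCC[C@H](C/C(=C\S(=O)(=O)c1ccc(C)cc1)[Se]c1ccccc1)OC(C)=O
F2 | step 9 | (R)-1-[(4-methylphenyl)sulfonyl]heptadec-1-yn-4-yl acetate | CCCCCCCCCCCCC[C@H](CC#CS(=O)(=O)c1ccc(C)cc1)OC(C)=O
F3 | step 9 | 5-[(4-methylphenyl)sulfonyl] derivative of 13 (sulfonyl on the ring CH carbon next to the silyloxy carbinol, ring carbinols arranged as in 13) | CCCCCCCCCCCCC[C@H](CC1=C(S(=O)(=O)c2ccc(C)cc2)[C@@H](O[Si](C)(C)C(C)(C)C)C=C(OC)[C@H]1OC(C)=O)OC(C)=O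
F4 | step 4 | tert-butyl{[(E)-4-chloro-3-methoxybut-2-en-1-yl]oxy}dimethylsilane | CC(C)(C)[Si](C)(C)OC/C=C(/OC)CCl
F5 | step 4 | (E)-4-[(tert-butyldimethylsilyl)oxy]-2-methoxybut-2-enal | CC(C)(C)[Si](C)(C)OC/C=C(/OC)C=O
F6 | step 10 | (1Z,3E)-2-methoxy-4-[(triethylsilyl)oxy]buta-1,3-dien-1-yl acetate | CC(=O)O/C=C(OC)/C=C/O[Si](CC)(CC)CC
F7 | step 10 | (1S,4R)-6-[(2R)-2-acetoxypentadecyl]-2-methoxy-4-[(triethylsilyl)oxy]cyclohexa-2,5-dien-1-yl acetate | CCCCCCCCCCCCC[C@H](CC1=C[C@@H](O[Si](CC)(CC)CC)C=C(OC)[C@H]1OC(C)=O)OC(C)=O
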